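**Strategy.** The flavonol is disconnected at C4–C4a of ring C. An (E)-3-aryloxy-2-benzyloxyacrylic acid, whose carboxyl lies cis to the ring A aryloxy group, is closed by intramolecular Friedel–Crafts acylation, which forms the pyranone in one operation. The step exploits C4a, the only unsubstituted carbon of ring A, which is ortho to the oxygens on C5 and C8a and para to the oxygen on C7. The precursor already carries O1–C2 and the C3 oxygen; these are set by addition–elimination of 5-(benzyloxy)-2,3,4-trimethoxyphenol on a stereodefined enol triflate of an α-benzyloxy β-ketoester. Four benzyl ethers are removed at the end by hydrogenolysis.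

Key step: step 10

Assumption: the alkene geometry set in step 7 is taken to pass unchanged through steps 8 and 9; a second geometric isomer, should it appear, would be removed by chromatography at ester 16.

Design choices:
- Acid 17 is made as the single E isomer and is not left to equilibrate. In the Z isomer the activated carboxyl would sit beside ring B and its 2'-benzyloxy oxygen, where acylation of ring B or lactonisation with loss of benzyl could compete.
- Phenol 8 is built by regiochemically defined steps, so no statistical monoprotection of a symmetric diol is needed.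
- A methyl ester is used so that the hydrolysis in step 9 is as easy as possible.
- Compounds 1, 9 and 12 are commercial.

**Route**

Step 1
Reactants: 1 2,3,4-trimethoxybenzaldehyde
Product: 2 5-bromo-2,3,4-trimethoxybenzaldehyde
Conditions: NBS, DMF, rt
Reagents that add atoms: N-bromosuccinimide, O=C1CCC(=O)N1Br
Why: Electrophilic aromatic bromination should go to C5, the position ortho to the C4 methoxy, para to the C2 methoxy and meta to the formyl group, where all directing effects agree.

Step 2
Reactants: 2 5-bromo-2,3,4-trimethoxybenzaldehyde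
Product: 4 5-bromo-2,3,4-trimethoxyphenol, via aryl formate 3 (not isolated)
Conditions: mCPBA, CH2Cl2, rt; then K2CO3, MeOH, rt
Reagents that add atoms: 3-chloroperoxybenzoic acid, OOC(=O)c1cccc(Cl)c1
Why: Baeyer–Villiger (Dakin-type) oxidation, in which the ortho and para methoxy groups favour aryl migration to the formate, which methanolysis then cleaves.

Step 3
Reactants: 4 5-bromo-2,3,4-trimethoxyphenol
Product: 5 1-(benzyloxy)-5-bromo-2,3,4-trimethoxybenzene
Conditions: BnBr, K2CO3, DMF, rt
Reagents that add atoms: benzyl bromide, BrCc1ccccc1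
Why: Williamson ether synthesis on an unhindered phenoxide.

Step 4
Reactants: 5 1-(benzyloxy)-5-bromo-2,3,4-trimethoxybenzene
Product: 8 5-(benzyloxy)-2,3,4-trimethoxyphenol, via aryllithium 6 (not isolated), via lithium aryltrimethoxyborate 7 (not isolated)
Conditions: n-BuLi, THF, −78 °C; B(OMe)3, −78 °C → rt; H2O2, aq. NaOH, 0 °C
Reagents that add atoms: hydrogen peroxide, OO
Why: Bromine–lithium exchange, borylation and oxidative carbon-to-oxygen migration of the borate replace bromine by hydroxyl at a fixed position, and the exchange at −78 °C should be faster than any attack on the benzyl ether.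

Step 5
Reactants: 9 2,5-dihydroxybenzoic acid
Product: 11 2,5-bis(benzyloxy)benzoic acid, via tribenzyl ester 10 (not isolated)
Conditions: BnBr (3.5 equiv), K2CO3, DMF, 70 °C; then NaOH, MeOH–H2O, reflux; then HCl
Reagents that add atoms: benzyl bromide, BrCc1ccccc1; sodium hydroxide, [Na+].[OH-]
Why: Williamson benzylation of both phenols and the carboxylate, then saponification of the benzyl ester alone, since aryl benzyl ethers are stable to hydroxide.

Step 6
Reactants: 11 2,5-bis(benzyloxy)benzoic acid; 12 methyl 2-(benzyloxy)acetate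
Product: 14 methyl (2RS)-2-(benzyloxy)-3-[2,5-bis(benzyloxy)phenyl]-3-oxopropanoate, via acid chloride 13 (not isolated)
Conditions: (COCl)2, cat. DMF, CH2Cl2, rt, then evaporation; 12 (2.2 equiv), LiN(SiMe3)2 (2.2 equiv), THF, −78 °C, then 13, −78 → 0 °C
Reagents that add atoms: none
Why: Crossed Claisen acylation of the lithium ester enolate by the acid chloride, with the second equivalent of enolate deprotonating the more acidic β-ketoester; the stereocentre is racemic and disappears in step 7.

Step 7
Reactants: 14 methyl (2RS)-2-(benzyloxy)-3-[2,5-bis(benzyloxy)phenyl]-3-oxopropanoate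
Product: 15 methyl (E)-2-(benzyloxy)-3-[2,5-bis(benzyloxy)phenyl]-3-{[(trifluoromethyl)sulfonyl]oxy}prop-2-enoate (triflate cis to the ester)
Conditions: NaH, CH2Cl2, 0 °C; Tf2O, −78 → 0 °C
Reagents that add atoms: trifluoromethanesulfonic anhydride, O=S(=O)(OS(=O)(=O)C(F)(F)F)C(F)(F)F
Why: O-sulfonylation of the sodium enolate, whose chelated form (sodium bridging the ketone and ester oxygens, aryl group next to the small benzyloxy group) should place the triflate cis to the ester.

Step 8
Reactants: 15 methyl (E)-2-(benzyloxy)-3-[2,5-bis(benzyloxy)phenyl]-3-{[(trifluoromethyl)sulfonyl]oxy}prop-2-enoate; 8 5-(benzyloxy)-2,3,4-trimethoxyphenol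
Product: 16 methyl (E)-2-(benzyloxy)-3-[5-(benzyloxy)-2,3,4-trimethoxyphenoxy]-3-[2,5-bis(benzyloxy)phenyl]prop-2-enoate (aryloxy group cis to the ester)
Conditions: Cs2CO3, MeCN, 0 °C → rt
Reagents that add atoms: none
Why: Nucleophilic vinylic substitution by addition–elimination, in which the caesium phenoxide adds to the β-carbon of the β-triflyloxy acrylate and rapid loss of triflate from the short-lived ester enolate should retain the geometry.

Step 9
Reactants: 16 methyl (E)-2-(benzyloxy)-3-[5-(benzyloxy)-2,3,4-trimethoxyphenoxy]-3-[2,5-bis(benzyloxy)phenyl]prop-2-enoate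
Product: 17 (E)-2-(benzyloxy)-3-[5-(benzyloxy)-2,3,4-trimethoxyphenoxy]-3-[2,5-bis(benzyloxy)phenyl]prop-2-enoic acid (carboxyl cis to the ring A aryloxy group)
Conditions: LiOH, THF–MeOH–H2O, 40 °C; then 1 M HCl, 0 °C, to pH 3
Reagents that add atoms: lithium hydroxide, [Li+].[OH-]
Why: Saponification by acyl substitution under basic conditions, which cannot isomerise the alkene, followed by cold, brief acidification that the push–pull enol ether should tolerate.

Step 10
Reactants: 17 (E)-2-(benzyloxy)-3-[5-(benzyloxy)-2,3,4-trimethoxyphenoxy]-3-[2,5-bis(benzyloxy)phenyl]prop-2-enoic acid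
Product: 19 3,5-bis(benzyloxy)-2-[2,5-bis(benzyloxy)phenyl]-6,7,8-trimethoxy-4H-chromen-4-one, via mixed anhydride 18 (not isolated)
Conditions: TFAA (3 equiv), CH2Cl2, 0 °C → rt
Reagents that add atoms: none
Why: TFAA converts the acid into mixed anhydride 18, which ionises to an acylium ion stabilised by the aryloxy donor on C2; this ion attacks C4a of ring A, and loss of the proton restores aromaticity and gives the 4-pyranone. The closest known reaction type is the intramolecular Friedel–Crafts acylation of 3-aryloxycinnamic acids to flavones. Ring C closes in a 6-exo mode at the acyl carbon, the arene π bond being endocyclic, and only the C4–C4a bond is formed. No stereocentre is created. The step needs selectivity for ring A over ring B and over ether oxygens: the E geometry holds the acyl carbon beside ring A and away from ring B and its 2'-benzyloxy oxygen, and C4a is the only unsubstituted ring A carbon, activated by the ortho oxygens on C5 and C8a and the para oxygen on C7. Low temperature and the absence of a strong Lewis acid should keep the benzyl ethers and the alkene geometry intact until closure.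

Step 11
Reactants: 19 3,5-bis(benzyloxy)-2-[2,5-bis(benzyloxy)phenyl]-6,7,8-trimethoxy-4H-chromen-4-one
Product: 20 2-(2,5-dihydroxyphenyl)-3,5-dihydroxy-6,7,8-trimethoxy-4H-chromen-4-one
Conditions: H2 (1 atm), 10% Pd/C, EtOAc–MeOH, rt; filtration and concentration under argon
Reagents that add atoms: none
Why: Catalytic hydrogenolysis of the four benzyl ethers, which should leave the tetrasubstituted C2–C3 bond of the chromone untouched; exclusion of air protects the hydroquinone of ring B.

**Compound list**

1 | 2,3,4-trimethoxybenzaldehyde | COc1ccc(C=O)c(OC)c1OC | starting material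
2 | 5-bromo-2,3,4-trimethoxybenzaldehyde | COc1c(Br)cc(C=O)c(OC)c1OC | intermediate
3 | 5-bromo-2,3,4-trimethoxyphenyl formate (not isolated) | COc1c(Br)cc(OC=O)c(OC)c1OC | intermediate
4 | 5-bromo-2,3,4-trimethoxyphenol | COc1c(Br)cc(O)c(OC)c1OC | intermediate
5 | 1-(benzyloxy)-5-bromo-2,3,4-trimethoxybenzene | COc1c(Br)cc(OCc2ccccc2)c(OC)c1OC | intermediate
6 | [5-(benzyloxy)-2,3,4-trimethoxyphenyl]lithium (not isolated) | [Li]c1cc(OCc2ccccc2)c(OC)c(OC)c1OC | intermediate
7 | lithium [5-(benzyloxy)-2,3,4-trimethoxyphenyl]trimethoxyborate (not isolated) | [Li+].CO[B-](OC)(OC)c1cc(OCc2ccccc2)c(OC)c(OC)c1OC | intermediate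
8 | 5-(benzyloxy)-2,3,4-trimethoxyphenol | Oc1cc(OCc2ccccc2)c(OC)c(OC)c1OC | intermediate
9 | 2,5-dihydroxybenzoic acid | O=C(O)c1cc(O)ccc1O | starting material
10 | benzyl 2,5-bis(benzyloxy)benzoate (not isolated) | O=C(OCc1ccccc1)c1cc(OCc2ccccc2)ccc1OCc1ccccc1 | intermediate
11 | 2,5-bis(benzyloxy)benzoic acid | O=C(O)c1cc(OCc2ccccc2)ccc1OCc1ccccc1 | intermediate
12 | methyl 2-(benzyloxy)acetate | COC(=O)COCc1ccccc1 | starting material
13 | 2,5-bis(benzyloxy)benzoyl chloride (not isolated) | O=C(Cl)c1cc(OCc2ccccc2)ccc1OCc1ccccc1 | intermediate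
14 | methyl (2RS)-2-(benzyloxy)-3-[2,5-bis(benzyloxy)phenyl]-3-oxopropanoate (racemic) | COC(=O)C(OCc1ccccc1)C(=O)c1cc(OCc2ccccc2)ccc1OCc1ccccc1 | intermediate
15 | methyl (E)-2-(benzyloxy)-3-[2,5-bis(benzyloxy)phenyl]-3-{[(trifluoromethyl)sulfonyl]oxy}prop-2-enoate | COC(=O)/C(OCc1ccccc1)=C(\OS(=O)(=O)C(F)(F)F)c1cc(OCc2ccccc2)ccc1OCc1ccccc1 | intermediate
16 | methyl (E)-2-(benzyloxy)-3-[5-(benzyloxy)-2,3,4-trimethoxyphenoxy]-3-[2,5-bis(benzyloxy)phenyl]prop-2-enoate | COC(=O)/C(OCc1ccccc1)=C(\Oc1cc(OCc2ccccc2)c(OC)c(OC)c1OC)c1cc(OCc2ccccc2)ccc1OCc1ccccc1 | intermediate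
17 | (E)-2-(benzyloxy)-3-[5-(benzyloxy)-2,3,4-trimethoxyphenoxy]-3-[2,5-bis(benzyloxy)phenyl]prop-2-enoic acid | OC(=O)/C(OCc1ccccc1)=C(\Oc1cc(OCc2ccccc2)c(OC)c(OC)c1OC)c1cc(OCc2ccccc2)ccc1OCc1ccccc1 | intermediate
18 | mixed anhydride of 17 and trifluoroacetic acid, E alkene (not isolated) | O=C(OC(=O)C(F)(F)F)/C(OCc1ccccc1)=C(\Oc1cc(OCc2ccccc2)c(OC)c(OC)c1OC)c1cc(OCc2ccccc2)ccc1OCc1ccccc1 | intermediate
19 | 3,5-bis(benzyloxy)-2-[2,5-bis(benzyloxy)phenyl]-6,7,8-trimethoxy-4H-chromen-4-one | COc1c(OC)c(OCc2ccccc2)c2c(=O)c(OCc3ccccc3)c(-c3cc(OCc4ccccc4)ccc3OCc3ccccc3)oc2c1OC | intermediate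
20 | 2-(2,5-dihydroxyphenyl)-3,5-dihydroxy-6,7,8-trimethoxy-4H-chromen-4-one (no stereocentre) | COc1c(OC)c(O)c2c(=O)c(O)c(-c3cc(O)ccc3O)oc2c1OC | target

**Step count**

Total steps: 11. Longest linear sequence: 8 steps (steps 1, 2, 3, 4, 8, 9, 10 and 11).

**Steps most likely to fail**

1. Step 10. The push–pull alkene may isomerise under acid before ring closure. The activated carboxyl would then be captured by the 2'-benzyloxy oxygen of ring B (lactonisation with loss of benzyl) or by ring B itself, and benzyl ethers may be lost to trifluoroacetic acid. The fallback makes the same C4–C4a bond under anionic conditions. It sets out from 8: bromination of the single ring C–H (NBS, CH2Cl2, −78 → 0 °C) should give 3-(benzyloxy)-2-bromo-4,5,6-trimethoxyphenol F1. Addition–elimination of F1 on triflate 15 under the conditions of step 8 should give methyl (E)-2-(benzyloxy)-3-[3-(benzyloxy)-2-bromo-4,5,6-trimethoxyphenoxy]-3-[2,5-bis(benzyloxy)phenyl]prop-2-enoate F2. Bromine–lithium exchange (n-BuLi, THF, −100 °C) and attack of the aryllithium on the neighbouring ester (Parham cyclisation) should then close ring C. The fallback comes back to the route at 19, needs no acid, and bypasses steps 9 and 10.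

2. Step 8. The phenoxide may attack sulfur and transfer the triflyl group, which returns the enolate of 14. Addition at the hindered, donor-substituted β-carbon may also be slow enough for the geometry to erode. The fallback forms the C–O bond by cross-coupling instead of addition–elimination. It sets out from 15 and 8: Pd2(dba)3, 2-(di-tert-butylphosphino)biphenyl, K3PO4, toluene, 80 °C. Zerovalent palladium inserts into the C–OTf bond with retention of geometry, and C–O reductive elimination follows. The fallback comes back to the route at 16 and makes no new compound.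

3. Step 9. Acyl substitution at the hindered ester may be slow, which would let hydroxide add at C3 of the acrylate and expel the aryloxide. The fallback uses an ester that is cleaved without a nucleophile at either carbon. It sets out from 11 (through 13) and 8. The crossed Claisen of step 6 is run on prop-2-en-1-yl 2-(benzyloxy)acetate F3, made from commercial benzyloxyacetic acid with allyl bromide and K2CO3 in DMF. This should give prop-2-en-1-yl (2RS)-2-(benzyloxy)-3-[2,5-bis(benzyloxy)phenyl]-3-oxopropanoate F4. Triflation as in step 7 should give prop-2-en-1-yl (E)-2-(benzyloxy)-3-[2,5-bis(benzyloxy)phenyl]-3-{[(trifluoromethyl)sulfonyl]oxy}prop-2-enoate F5. Addition–elimination of 8 as in step 8 should give prop-2-en-1-yl (E)-2-(benzyloxy)-3-[5-(benzyloxy)-2,3,4-trimethoxyphenoxy]-3-[2,5-bis(benzyloxy)phenyl]prop-2-enoate F6. Deallylation through a π-allyl complex (Pd(PPh3)4, morpholine, THF, rt) should release the acid under neutral conditions. The fallback comes back to the route at 17.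

**Further compounds**

F1 | step 10 | 3-(benzyloxy)-2-bromo-4,5,6-trimethoxyphenol | Oc1c(Br)c(OCc2ccccc2)c(OC)c(OC)c1OC
F2 | step 10 | methyl (E)-2-(benzyloxy)-3-[3-(benzyloxy)-2-bromo-4,5,6-trimethoxyphenoxy]-3-[2,5-bis(benzyloxy)phenyl]prop-2-enoate | COC(=O)/C(OCc1ccccc1)=C(\Oc1c(Br)c(OCc2ccccc2)c(OC)c(OC)c1OC)c1cc(OCc2ccccc2)ccc1OCc1ccccc1
F0 | step 8 | none | none
F3 | step 9 | prop-2-en-1-yl 2-(benzyloxy)acetate | C=CCOC(=O)COCc1ccccc1
F4 | step 9 | prop-2-en-1-yl (2RS)-2-(benzyloxy)-3-[2,5-bis(benzyloxy)phenyl]-3-oxopropanoate | C=CCOC(=O)C(OCc1ccccc1)C(=O)c1cc(OCc2ccccc2)ccc1OCc1ccccc1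
F5 | step 9 | prop-2-en-1-yl (E)-2-(benzyloxy)-3-[2,5-bis(benzyloxy)phenyl]-3-{[(trifluoromethyl)sulfonyl]oxy}prop-2-enoate | C=CCOC(=O)/C(OCc1ccccc1)=C(\OS(=O)(=O)C(F)(F)F)c1cc(OCc2ccccc2)ccc1OCc1ccccc1
F6 | step 9 | prop-2-en-1-yl (E)-2-(benzyloxy)-3-[5-(benzyloxy)-2,3,4-trimethoxyphenoxy]-3-[2,5-bis(benzyloxy)phenyl]prop-2-enoate | C=CCOC(=O)/C(OCc1ccccc1)=C(\Oc1cc(OCc2ccccc2)c(OC)c(OC)c1OC)c1cc(OCc2ccccc2)ccc1OCc1ccccc1
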